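(All constants are those of an exercise, and the outcome is calculated.)

If second nucleophile can reach target at all, the question is what share of it does, so here is the flask before I reckon that share.

    starting material → intermediate (k1 = 0.17 s⁻¹)
    first nucleophile + intermediate → target (k2 = 1000 M⁻¹ s⁻¹)
    second nucleophile + intermediate → other capture product (k3 = 97 M⁻¹ s⁻¹)
    intermediate → solvolysis product (k4 = 0.39 s⁻¹)
    second nucleophile → decomposed reagent (k5 = 0.14 s⁻¹)
    second nucleophile + target → over-reaction product (k6 = 35 M⁻¹ s⁻¹)

common to all: first nucleophile 2.00 mM; time 3.0 min

| charge | starting material | second nucleophile | remark |
|---|---|---|---|
| south-east | 2.0 mM | 1.40 mM | everything together at the start |
| north | 2.0 mM | 1.40 mM (fed, over 2.0 min) | all else is in the flask from the start; the feed brings no volume worth counting |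
| north-west | 2.0 mM (fed, over 2.0 min) | 1.40 mM | all else is in the flask from the start; the feed brings no volume worth counting |

* the best flask by amount of target, in percent of the starting material charged; "all alike" if 1.5 percentage points covers them all (south-east / north / north-west / all alike)
* amount of target at the end, in percent of the starting material charged, south-east
* amount of target at the end, in percent of the starting material charged, north
* amount of target at the end, in percent of the starting material charged, north-west

First comes the ceiling. Starting material and first nucleophile are charged equally, so, leaving the small capture by second nucleophile aside, the fraction b of first nucleophile left equals the fraction of the charge lost to solvolysis. That fraction obeys b = exp(−κb), where κ is capture at full first nucleophile over solvolysis, 5.13. One Newton step gives 74.3% of the charge captured, as target or as what target becomes.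

What I carry is the raid number g, the attack of second nucleophile on a whole charge of target over its own decay, 0.500. With target at fraction p of the charge, second nucleophile goes onto target with share gp/(1+gp).

One extreme is a flask with no target while second nucleophile lives: the raid takes nothing, and target stands at the ceiling. The other has target at the ceiling for as long as second nucleophile lives, which I reckon costs 19.0% of the charge and leaves 55.3%. I expect the real flasks between these two.

In north, the half-life of starting material, 0.068 min, is far shorter than the feed, so I put that flask at the second extreme. In north-west, one lifetime of second nucleophile is 5.95% of the feed, so I take p at that fraction and reckon the loss at 2.02% and target at 72.3%. South-east, where starting material goes at 0.17 s⁻¹ and second nucleophile decays at 0.14 s⁻¹, I place between north and north-west.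

The forecast gives north-west as best at 72% (70% to 74%), south-east 60% (57% to 63%) and north 56% (53% to 59%), holding that “feeding the starting material slowly lets that reagent decay before much target exists”. Its order is mine.

The simulation gives north-west as best: north-west 73.0%, south-east 63.0%, north 56.9%. In north, g with target at 57.7% after 2.00 min puts the raid loss at 15.7% of the charge, and that flask ends with 16.8% of over-reaction product. In north-west, second nucleophile has a half-life by its decay of 0.083 min, far shorter than the 1.03 min by which half of the capture to target is done; g on one lifetime of the feed gave 2.02%, and that flask ends with 0.779% of over-reaction product.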